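**Remark on the chemistry.** Flavone numbering is used for all intermediates (O1, C2, C3, C4, C4a, C5 to C8, C8a; ring B primed, prenyl carbons doubly primed). The target has no stereocentre; the one centre that appears on the way (C2 of 12) is racemic and becomes sp2 in the key step.

## The problem

Isolicoflavonol is 3,5,7,4'-tetrahydroxyflavone with a 3-methylbut-2-enyl (prenyl) group at C3', ortho to O4'. Ring A (C4a, C5 to C8, C8a, with oxygen at C5 and C7) is fused to the 4-pyranone ring C through C4a–C8a, and ring B sits on C2. A synthesis therefore has to decide how C4–C4a, O1–C2 and C2–C3 are made and when O3 is introduced. With no stereocentre, the control problems are regiochemical: chromone against coumarin or aurone closure, oxygen at C3, and the prenyl group at C3' only. The prenyl group is the fragile part. Next to a free phenol its alkene closes to a 2,2-dimethylchroman under Brønsted or Lewis acid, it is reduced under hydrogenolysis, and it is attacked by electrophilic oxidants; late acid-labile or benzyl protecting groups and peracid-type oxidations are therefore excluded. The 3-hydroxy-4-pyranone enol is oxidised by air in base, so the hydroxyls should be unveiled last, under mild and oxygen-free conditions. The enabling feature is ring A: C5, C7 and C8a carry oxygen and C4a carries C4, the pattern of a C-acylated benzene-1,3,5-triol, and this triol is threefold symmetric, so acylation at any carbon and closure through either flanking oxygen give the same ring system. The rest, C4 at the acid level, C3 bearing O3 and C2 at the ketone level bearing ring B, is an α-oxygenated aroylacetic ester, so one three-carbon partner can bring in every oxidation level of ring C.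

## Retrosynthesis

**17 to 16.** The last cut removes only the acyl groups on O3 and O4'. Esters that fall to methoxide are preferred to acetals or benzyl ethers, because their removal needs neither acid nor hydrogen. O5 and O7 need no protection. Diester 16 is no simpler in skeleton, but it is the form in which the flavonol can leave a hot melt; the forward step asks only for transesterification under argon.

**16 to 12 and 13 (key disconnection).** The bonds C4–C4a and O1–C2 are cut, which separates phloroglucinol 13 from the α-benzoyloxy β-ketoester 12.
- Against its neighbours: cutting C2–C3 and O1–C2 would need an ω-oxygenated acylphloroglucinol and protection or sacrifice of the ring A hydroxyls; cutting C2–C1' would need a 2-halogenated 3-oxychromone.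
- Gain: 13 is used as purchased, and ring B, C2, C3, O3 and C4 all move into one acyclic ester. A tricycle becomes a symmetric triol plus a monoaryl ketoester.
- Demands on the forward reaction: chromone and not coumarin mode, no acid, and survival of both ester groups at about 240 °C among free phenols.
- Choice of groups: O4' carries a hindered pivalate, so the ortho-prenylphenol stays covered and cannot close to a chroman. O3 carries a benzoate, which has no enolisable hydrogen. Acetates would be passed on to phloroglucinol more easily, where a Fries shift would fix them as C-acetyl by-products.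

**12 to 10 and 11.** The C3–O3 bond is cut. Bringing the oxygen in together with the C2–C3 bond, by acylating a glycolate enolate, would put an α-oxygenated ester enolate next to base-labile esters. Oxidation of the doubly activated methylene of 10 with dibenzoyl peroxide 11 is more dependable, and it delivers the benzoate directly without an oxidant such as PhI(OAc)2 or Pb(OAc)4 that might touch the alkene. The forward step must stop after one benzoyloxylation.

**10 to 6 and 8 (through 9, made with 7).** The C2–C3 bond is cut. A Claisen condensation of a benzoate ester with the lithium enolate of ethyl acetate was set aside: the enolate would also attack the aryl pivalate, and with the phenol left free the para-phenoxide deactivates the ester. Acyl imidazolide 9, from acid 6 and carbonyldiimidazole 7, reacts with the magnesium enolate of potassium ethyl malonate 8 under neutral conditions. No HCl is formed, as it would be on the way through an acid chloride, so the alkene is safe.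

**6 to 4 and 5; 4 to 3.** The O4'–acyl bond and the methyl ester are cut. Hydrolysis comes first, because saponification after acylation would strip the pivalate. Pivaloyl chloride 5 then acylates only the phenoxide in aqueous base.

**3 to 1 and 2.** The C3'–C1'' bond is cut. In methyl 4-hydroxybenzoate 1 the para position is blocked and the two ortho positions are equivalent, so ortho C-alkylation of the phenoxide with prenyl bromide 2 can give only one C-prenyl compound. The forward reaction must favour carbon over oxygen and attack at the primary carbon of the allylic bromide. A longer ether-rearrangement sequence is kept in reserve.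

## Roads not taken

**Alternative 1:** Ring B is built by cycloaddition. C1'–C2' and C5'–C6' are cut. In the forward direction 2-ethynyl-3,5,7-tris(methoxymethoxy)chromen-4-one A2 and 2-(tert-butyldimethylsilyloxy)-3-(3-methylbut-2-enyl)buta-1,3-diene A3 would undergo a thermal Diels–Alder reaction, and DDQ in the same pot would aromatise the adduct to 3,5,7-tris(methoxymethoxy)-4'-O-(tert-butyldimethylsilyl)isolicoflavonol A1. Fluoride and then acid would be needed to take A1 on to the target.
- Merits: the silyloxy group of A3 directs itself para to the chromone, so the 3',4' pattern of A1 is written into the diene. The prenyl group arrives by carbon–carbon bond construction rather than by phenoxide alkylation, and in this respect the road is better than step 1 of the chosen plan. It also never exceeds moderate temperatures.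
- Weak points: ring B is an arene that is sold with its oxygen and its carboxyl carbon in place. A2 needs a fully protected 3,5,7-trioxygenated chromone with an alkyne at C2, and A3 comes from a polymerisation-prone α-methylene ketone. DDQ meets an allylic and benzylic prenyl group on the way to A1. The three methoxymethyl groups of A1 must finally be removed with acid next to the ortho-prenylphenol.
- Comparison: the chosen plan has a less selective prenylation and a hot step, but sets against this a seven-step sequence from commodity arenes and an acid-free ending.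

**Alternative 2:** Ring A is folded biomimetically. The cut is C4a–C5 (equivalent to C4a–C8a at that stage). Mg(OMe)2 would cyclise methyl (E)-9-[4-(methoxymethoxy)-3-(3-methylbut-2-enyl)phenyl]-3,5,7-trioxonon-8-enoate A5 by Claisen condensation to the chalcone (E)-3-[4-(methoxymethoxy)-3-(3-methylbut-2-enyl)phenyl]-1-(2,4,6-trihydroxyphenyl)prop-2-en-1-one A4.
- Merits: it follows the biosynthesis, forms ring A under mild basic conditions, and never stresses the prenyl group thermally, which is gentler than the chosen fusion.
- Weak points: A5 is a poly-β-carbonyl chain that also closes to pyranones or folds by aldol reaction. The ring it makes is only an acylphloroglucinol, which one acylation of phloroglucinol 13 provides. A4 still lacks O1–C2 and O3, and oxidative cyclisation of chalcones with a 6'-oxygen (Algar–Flynn–Oyamada) tends towards aurones unless ring A is protected first. The methoxymethyl group of A4 needs acid at the end.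
- Comparison: the chosen plan reaches the flavonol oxidation level, with O3 in place, in the ring-forming step itself.

**Alternative 3:** Ring A is built by Danheiser benzannulation on a pyranone derived from kojic acid A9. Four bonds are cut: C8–C8a, C7–C8, C5–C6 and C4a–C5. Photolysis of 6-(diazoacetyl)-3-(methoxymethoxy)-2-[4-(methoxymethoxy)-3-(3-methylbut-2-enyl)phenyl]pyran-4-one A7 with triisopropylsiloxyacetylene A8 would give 3,4'-bis(methoxymethoxy)-7-O-triisopropylsilylisolicoflavonol A6. The sequence is Wolff rearrangement, ketene–alkyne [2+2] addition, four-electron ring opening and six-electron closure.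
- Merits: the cascade runs near room temperature, and ring C with O3 and ring B is finished in A7 beforehand. O5 and O7 emerge differentiated in A6. In thermal mildness it is clearly better than a 240 °C melt.
- Weak points: A7 requires arylation of the pyranone ring of A9, oxidation of the hydroxymethyl group to the acid and diazomethane homologation. A8 is a sensitive ynol ether that has to be prepared and used fresh. The prenyl alkene is exposed to ketene intermediates, and the 4-pyranone chromophore can itself rearrange on irradiation. The O5/O7 differentiation in A6 is of no use for this target. Acid is again needed for the methoxymethyl groups of A6. The step count is roughly double.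
- Comparison: the chosen plan accepts one short hot step, with O4' and O3 protected against it, in return for commercial ring A and far fewer operations.

Key step: step 6

## Route

**Step 1**
Reactants: 1 methyl 4-hydroxybenzoate; 2 1-bromo-3-methylbut-2-ene (prenyl bromide)
Product: 3 methyl 4-hydroxy-3-(3-methylbut-2-enyl)benzoate
Conditions: NaH (1.05 equiv), toluene, 0 °C to rt; then 2, rt, dark
Reagents that add atoms: 1-bromo-3-methylbut-2-ene (2), CC(C)=CCBr
Why: Ortho C-alkylation of an ambident phenoxide: as a tight sodium ion aggregate in toluene the phenoxide should react at carbon and not at oxygen, the para position is blocked and both ortho positions are equivalent. SN2 attack at the primary allylic carbon keeps the prenyl group linear.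

**Step 2**
Reactants: 3 methyl 4-hydroxy-3-(3-methylbut-2-enyl)benzoate
Product: 4 4-hydroxy-3-(3-methylbut-2-enyl)benzoic acid
Conditions: 2 M NaOH, MeOH, 65 °C; then 1 M HCl to pH 3, 0 °C
Reagents that add atoms: sodium hydroxide, [Na+].[OH-]
Why: Ester saponification; the prenyl group is inert to aqueous base, and cold dilute acid in the work-up should avoid closure of the ortho-prenylphenol to a chroman.

**Step 3**
Reactants: 4 4-hydroxy-3-(3-methylbut-2-enyl)benzoic acid; 5 2,2-dimethylpropanoyl chloride (pivaloyl chloride)
Product: 6 4-(2,2-dimethylpropanoyloxy)-3-(3-methylbut-2-enyl)benzoic acid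
Conditions: 5 (1.2 equiv), 2 M NaOH (2.5 equiv), THF/H2O, 0 °C; then 1 M HCl to pH 3, 0 °C
Reagents that add atoms: 2,2-dimethylpropanoyl chloride (5), CC(C)(C)C(=O)Cl
Why: Schotten–Baumann acylation: in the dianion the phenoxide is acylated while the carboxylate stays free, since any mixed anhydride is hydrolysed in the alkaline medium. The hindered pivalate is chosen to hold O4' through steps 4 to 6.

**Step 4**
Reactants: 6 4-(2,2-dimethylpropanoyloxy)-3-(3-methylbut-2-enyl)benzoic acid; 7 1,1'-carbonyldiimidazole; 8 potassium 3-ethoxy-3-oxopropanoate (potassium ethyl malonate)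
Product: 10 ethyl 3-[4-(2,2-dimethylpropanoyloxy)-3-(3-methylbut-2-enyl)phenyl]-3-oxopropanoate, via acyl imidazolide 9 (not isolated)
Conditions: 7 (1.1 equiv), THF, rt; then 8, MgCl2, Et3N, THF/MeCN, rt to 45 °C; 1 M HCl, 0 °C
Reagents that add atoms: potassium 3-ethoxy-3-oxopropanoate (8), CCOC(=O)CC(=O)[O-].[K+]; 1,1'-carbonyldiimidazole (7), O=C(n1ccnc1)n1ccnc1 (its imidazolyl group is carried only by intermediate 9)
Why: Masamune–Brooks homologation: acyl imidazolide 9 C-acylates the magnesium enolate of the malonate half ester, and decarboxylation gives the β-ketoester. The conditions are neutral, involve no ester enolate and release no HCl, so the aryl pivalate and the alkene should both survive.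

**Step 5**
Reactants: 10 ethyl 3-[4-(2,2-dimethylpropanoyloxy)-3-(3-methylbut-2-enyl)phenyl]-3-oxopropanoate; 11 dibenzoyl peroxide
Product: 12 ethyl 2-(benzoyloxy)-3-[4-(2,2-dimethylpropanoyloxy)-3-(3-methylbut-2-enyl)phenyl]-3-oxopropanoate (racemic)
Conditions: NaH (1.0 equiv), THF, 0 °C; enolate added slowly to 11 (1.0 equiv) in THF, 0 °C to rt; cold 1 M HCl
Reagents that add atoms: dibenzoyl peroxide (11), O=C(OOC(=O)c1ccccc1)c1ccccc1
Why: Electrophilic α-benzoyloxylation of a β-dicarbonyl enolate by a diacyl peroxide (substitution at the peroxide oxygen); at or below room temperature the peroxide does not form radicals and leaves the alkene alone. The new centre is racemic and is lost in step 6; inverse addition is meant to limit a second oxidation.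

**Step 6**
Reactants: 12 ethyl 2-(benzoyloxy)-3-[4-(2,2-dimethylpropanoyloxy)-3-(3-methylbut-2-enyl)phenyl]-3-oxopropanoate; 13 phloroglucinol (benzene-1,3,5-triol)
Product: 16 3-O-benzoyl-4'-O-pivaloylisolicoflavonol, via benzoyloxy acylketene 14 (not isolated), via C-acylphloroglucinol diketone 15 (not isolated)
Conditions: 13 (2 equiv, anhydrous), neat melt, 240 °C, Ar stream, 15 min (EtOH and H2O swept out)
Reagents that add atoms: phloroglucinol (13), Oc1cc(O)cc(O)c1
Why: Mentzer pyrone synthesis, the acid-free thermal fusion of phloroglucinol with an aroylacetic ester. In the melt 12 loses ethanol to give α-oxoketene 14, which acylates 13 at carbon, either directly or by O-acylation and thermal acyl shift, and so forms C4–C4a in diketone 15. A flanking hydroxyl of 15 then adds to the aryl ketone carbon (6-exo-trig) and the hemiketal loses water, which forms O1–C2 and closes ring C as an aromatic 4-pyranone. The closest known reactions are the fusion of phloroglucinol with ethyl aroylacetates, α-substituted ones included, to 5,7-dihydroxyflavones, and the cyclodehydration of α-benzoyloxy ortho-hydroxydibenzoylmethanes to 3-benzoyloxyflavones. No stereocentre is formed, and the racemic centre of 12 becomes the sp2 carbon C3. The selectivity needed is chromone against coumarin mode: without acid the ketone is not activated for attack by the ring carbon, the ketene delivers the ester carbon to the ring, and the α-substituent further disfavours the coumarin mode. The threefold symmetry of 13 makes its three ring carbons and, after acylation, the two flanking hydroxyls equivalent, so ring A can form in one way only. The hindered pivalate keeps O4' covered so the prenyl group cannot close to a chroman in the hot phenolic melt, the benzoate has no enolisable hydrogen, and an acyl group that strays to O5 or O7 is removed in step 7.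

**Step 7**
Reactants: 16 3-O-benzoyl-4'-O-pivaloylisolicoflavonol
Product: 17 isolicoflavonol
Conditions: K2CO3 (3 equiv), degassed MeOH, Ar, rt to 40 °C; then 1 M HCl to pH 4, 0 °C
Reagents that add atoms: none
Why: Base-mediated transesterification (Zemplén-type methanolysis): methoxide cleaves the enol-type 3-O-benzoate and the activated aryl pivalate as their methyl esters. Neither acid nor hydrogen is involved, so the prenyl group is untouched, and exclusion of air protects the flavonol anion.

## Compound list

1 | methyl 4-hydroxybenzoate | COC(=O)c1ccc(O)cc1 | starting material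
2 | 1-bromo-3-methylbut-2-ene (prenyl bromide) | CC(C)=CCBr | starting material
3 | methyl 4-hydroxy-3-(3-methylbut-2-enyl)benzoate | COC(=O)c1ccc(O)c(CC=C(C)C)c1 | intermediate
4 | 4-hydroxy-3-(3-methylbut-2-enyl)benzoic acid | OC(=O)c1ccc(O)c(CC=C(C)C)c1 | intermediate
5 | 2,2-dimethylpropanoyl chloride (pivaloyl chloride) | CC(C)(C)C(=O)Cl | starting material
6 | 4-(2,2-dimethylpropanoyloxy)-3-(3-methylbut-2-enyl)benzoic acid | CC(C)=CCc1cc(C(=O)O)ccc1OC(=O)C(C)(C)C | intermediate
7 | 1,1'-carbonyldiimidazole | O=C(n1ccnc1)n1ccnc1 | starting material
8 | potassium 3-ethoxy-3-oxopropanoate (potassium ethyl malonate) | CCOC(=O)CC(=O)[O-].[K+] | starting material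
9 | [4-(imidazole-1-carbonyl)-2-(3-methylbut-2-enyl)phenyl] 2,2-dimethylpropanoate (acyl imidazolide, not isolated) | CC(C)=CCc1cc(C(=O)n2ccnc2)ccc1OC(=O)C(C)(C)C | intermediate
10 | ethyl 3-[4-(2,2-dimethylpropanoyloxy)-3-(3-methylbut-2-enyl)phenyl]-3-oxopropanoate | CCOC(=O)CC(=O)c1ccc(OC(=O)C(C)(C)C)c(CC=C(C)C)c1 | intermediate
11 | dibenzoyl peroxide | O=C(OOC(=O)c1ccccc1)c1ccccc1 | starting material
12 | ethyl 2-(benzoyloxy)-3-[4-(2,2-dimethylpropanoyloxy)-3-(3-methylbut-2-enyl)phenyl]-3-oxopropanoate (racemic) | CCOC(=O)C(OC(=O)c1ccccc1)C(=O)c1ccc(OC(=O)C(C)(C)C)c(CC=C(C)C)c1 | intermediate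
13 | phloroglucinol (benzene-1,3,5-triol) | Oc1cc(O)cc(O)c1 | starting material
14 | 2-(benzoyloxy)-3-[4-(2,2-dimethylpropanoyloxy)-3-(3-methylbut-2-enyl)phenyl]-3-oxoprop-1-en-1-one (α-oxoketene, not isolated) | O=C=C(OC(=O)c1ccccc1)C(=O)c1ccc(OC(=O)C(C)(C)C)c(CC=C(C)C)c1 | intermediate
15 | 2-(benzoyloxy)-1-[4-(2,2-dimethylpropanoyloxy)-3-(3-methylbut-2-enyl)phenyl]-3-(2,4,6-trihydroxyphenyl)propane-1,3-dione (not isolated) | O=C(c1c(O)cc(O)cc1O)C(OC(=O)c1ccccc1)C(=O)c1ccc(OC(=O)C(C)(C)C)c(CC=C(C)C)c1 | intermediate
16 | 3-O-benzoyl-4'-O-pivaloylisolicoflavonol, [2-[4-(2,2-dimethylpropanoyloxy)-3-(3-methylbut-2-enyl)phenyl]-5,7-dihydroxy-4-oxochromen-3-yl] benzoate | CC(C)=CCc1cc(-c2oc3cc(O)cc(O)c3c(=O)c2OC(=O)c2ccccc2)ccc1OC(=O)C(C)(C)C | intermediate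
17 | isolicoflavonol, 3,5,7-trihydroxy-2-[4-hydroxy-3-(3-methylbut-2-enyl)phenyl]chromen-4-one | CC(C)=CCc1cc(-c2oc3cc(O)cc(O)c3c(=O)c2O)ccc1O | target

## Step count and risks

Total step count: 7. Longest linear sequence: 7 steps (1 to 3, 4, 6, 10, 12, 16, 17).

**Step 6 (key step).** Most likely to go wrong: transfer of the benzoyl group from 12 or 14 to the excess phloroglucinol, or thermal breakdown of the α-benzoyloxy acylketene, may outrun C-acylation, because the known fusions carry simpler α-substituents and the melt is full of free phenols. Less likely is loss of the pivalate followed by closure of the prenyl group onto O4'. Fallback: ring C is closed through C2–C3 and O1–C2 instead (Allan–Robinson flavonol synthesis). It sets out from acid 6 and phloroglucinol 13 and comes back at target 17. DCC (0.5 equiv, CH2Cl2) turns 6 into 4-(2,2-dimethylpropanoyloxy)-3-(3-methylbut-2-enyl)benzoic anhydride F1. Houben–Hoesch acylation of 13 with cyanomethyl benzoate (ZnCl2, HCl, Et2O, 0 °C) gives [2-(benzoyloxy)-1-(2,4,6-trihydroxyphenyl)ethylidene]ammonium chloride F2, which warm water hydrolyses to 2-oxo-2-(2,4,6-trihydroxyphenyl)ethyl benzoate F3. Heating F3 with F1 and Et3N in a sealed vessel at about 160 °C should give the O-aroylated flavonol, represented by 3-O-benzoyl-4'-O-pivaloyl-7-O-[4-(2,2-dimethylpropanoyloxy)-3-(3-methylbut-2-enyl)benzoyl]isolicoflavonol F4. KOH in degassed aqueous methanol, then cold dilute acid, removes every acyl group and gives 17.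

**Step 1.** Most likely to go wrong: O-alkylation and a second alkylation compete with ortho C-alkylation, because the phenoxide is ambident and the ester lowers the nucleophilicity of the ring. Fallback: the prenyl group is delivered by sigmatropic rearrangement, setting out from 1 and coming back at 3. Alkylation of 1 with 3-chloro-3-methylbut-1-yne (DBU, CuCl2 cat., MeCN, 0 °C) gives methyl 4-[(2-methylbut-3-yn-2-yl)oxy]benzoate F5. Semihydrogenation (H2, Pd/CaCO3 poisoned with Pb(OAc)2, quinoline) gives methyl 4-[(2-methylbut-3-en-2-yl)oxy]benzoate F6. Aromatic Claisen rearrangement in N,N-diethylaniline at about 190 °C moves the allyl unit to the ortho carbon with allylic inversion and gives 3.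

**Step 5.** Most likely to go wrong: a second benzoyloxylation, because the product is more acidic than 10 and can be deprotonated by unreacted enolate; some radical decomposition of the peroxide at the allylic positions is also possible. Fallback: the C–O bond is made by carbenoid insertion, setting out from 10 and coming back at 12. Regitz diazo transfer (4-acetamidobenzenesulfonyl azide, Et3N, MeCN) gives ethyl 2-diazo-3-[4-(2,2-dimethylpropanoyloxy)-3-(3-methylbut-2-enyl)phenyl]-3-oxopropanoate F7. Rh2(OAc)4 (cat.) with excess benzoic acid in CH2Cl2 should then insert the carbenoid into the O–H bond of the acid and give 12.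

**Step 4.** Most likely to go wrong: acyl transfer from the aryl pivalate to the liberated imidazole, or incomplete C-acylation of the magnesium malonate by the electron-rich, ortho-substituted acyl imidazolide. Fallback: the two-carbon unit comes from Meldrum's acid, setting out from 6 and coming back at 10. Coupling of 6 with Meldrum's acid (DCC, DMAP, CH2Cl2, 0 °C to rt) gives 5-[[4-(2,2-dimethylpropanoyloxy)-3-(3-methylbut-2-enyl)phenyl](hydroxy)methylidene]-2,2-dimethyl-1,3-dioxane-4,6-dione F8. Heating F8 in ethanol at 80 °C opens it through the acylketene and gives 10.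

## Further compounds

F1 | step 6 | 4-(2,2-dimethylpropanoyloxy)-3-(3-methylbut-2-enyl)benzoic anhydride | CC(C)=CCc1cc(C(=O)OC(=O)c2ccc(OC(=O)C(C)(C)C)c(CC=C(C)C)c2)ccc1OC(=O)C(C)(C)C
F2 | step 6 | [2-(benzoyloxy)-1-(2,4,6-trihydroxyphenyl)ethylidene]ammonium chloride | [NH2+]=C(COC(=O)c1ccccc1)c1c(O)cc(O)cc1O.[Cl-]
F3 | step 6 | 2-oxo-2-(2,4,6-trihydroxyphenyl)ethyl benzoate | O=C(COC(=O)c1ccccc1)c1c(O)cc(O)cc1O
F4 | step 6 | 3-O-benzoyl-4'-O-pivaloyl-7-O-[4-(2,2-dimethylpropanoyloxy)-3-(3-methylbut-2-enyl)benzoyl]isolicoflavonol | CC(C)=CCc1cc(-c2oc3cc(OC(=O)c4ccc(OC(=O)C(C)(C)C)c(CC=C(C)C)c4)cc(O)c3c(=O)c2OC(=O)c5ccccc5)ccc1OC(=O)C(C)(C)C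
F5 | step 1 | methyl 4-[(2-methylbut-3-yn-2-yl)oxy]benzoate | COC(=O)c1ccc(OC(C)(C)C#C)cc1
F6 | step 1 | methyl 4-[(2-methylbut-3-en-2-yl)oxy]benzoate | COC(=O)c1ccc(OC(C)(C)C=C)cc1
F7 | step 5 | ethyl 2-diazo-3-[4-(2,2-dimethylpropanoyloxy)-3-(3-methylbut-2-enyl)phenyl]-3-oxopropanoate | CCOC(=O)C(=[N+]=[N-])C(=O)c1ccc(OC(=O)C(C)(C)C)c(CC=C(C)C)c1
F8 | step 4 | 5-[[4-(2,2-dimethylpropanoyloxy)-3-(3-methylbut-2-enyl)phenyl](hydroxy)methylidene]-2,2-dimethyl-1,3-dioxane-4,6-dione | CC1(C)OC(=O)C(=C(O)c2ccc(OC(=O)C(C)(C)C)c(CC=C(C)C)c2)C(=O)O1
A1 | alternative 1 | 3,5,7-tris(methoxymethoxy)-4'-O-(tert-butyldimethylsilyl)isolicoflavonol | CC(C)=CCc1cc(-c2oc3cc(OCOC)cc(OCOC)c3c(=O)c2OCOC)ccc1O[Si](C)(C)C(C)(C)C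
A2 | alternative 1 | 2-ethynyl-3,5,7-tris(methoxymethoxy)chromen-4-one | C#Cc1oc2cc(OCOC)cc(OCOC)c2c(=O)c1OCOC
A3 | alternative 1 | 2-(tert-butyldimethylsilyloxy)-3-(3-methylbut-2-enyl)buta-1,3-diene | C=C(O[Si](C)(C)C(C)(C)C)C(=C)CC=C(C)C
A4 | alternative 2 | (E)-3-[4-(methoxymethoxy)-3-(3-methylbut-2-enyl)phenyl]-1-(2,4,6-trihydroxyphenyl)prop-2-en-1-one | CC(C)=CCc1cc(/C=C/C(=O)c2c(O)cc(O)cc2O)ccc1OCOC
A5 | alternative 2 | methyl (E)-9-[4-(methoxymethoxy)-3-(3-methylbut-2-enyl)phenyl]-3,5,7-trioxonon-8-enoate | COC(=O)CC(=O)CC(=O)CC(=O)/C=C/c1ccc(OCOC)c(CC=C(C)C)c1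
A6 | alternative 3 | 3,4'-bis(methoxymethoxy)-7-O-triisopropylsilylisolicoflavonol | CC(C)=CCc1cc(-c2oc3cc(O[Si](C(C)C)(C(C)C)C(C)C)cc(O)c3c(=O)c2OCOC)ccc1OCOC
A7 | alternative 3 | 6-(diazoacetyl)-3-(methoxymethoxy)-2-[4-(methoxymethoxy)-3-(3-methylbut-2-enyl)phenyl]pyran-4-one | [N-]=[N+]=CC(=O)c1cc(=O)c(OCOC)c(-c2ccc(OCOC)c(CC=C(C)C)c2)o1
A8 | alternative 3 | ethynyloxy(triisopropyl)silane (triisopropylsiloxyacetylene) | C#CO[Si](C(C)C)(C(C)C)C(C)C
A9 | alternative 3 | kojic acid, 5-hydroxy-2-(hydroxymethyl)pyran-4-one | O=c1cc(CO)occ1O
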